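**Plan**
- Retrosynthesis: open the lactone at the C19 acyl–O bond and take the C4 methyl back to a C4 geminal diester; cut ring B at C7–C8 and C9–C10 (quinone [4+2]); cut the diene at C6=C7 (Wittig), C5=C10 (aldol condensation), C4–C5 (allylation) and C1–C10 (Suzuki–Miyaura).
- Enabling feature: ring C (C8, C9, C11–C14) carries para oxygens at C11 and C14, so it is the reduced form of 2-isopropyl-3-methoxybenzoquinone. The unsubstituted C8=C9 edge of that quinone is a dienophile, and ring B is the six-membered ring it forms with a C7=C6–C5=C10 diene on ring A, whose substituted terminus becomes the quaternary C10.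
- Forward order: ring C as quinone 5 (three steps) and ring A as vinylcyclohexene 15 (six steps) are made separately; the Diels–Alder reaction closes ring B; the lactone ring closes last; C7 oxidation and unmasking of the hydroquinone finish the synthesis.
- Stereochemistry: C10 comes from the chiral titanium Lewis acid in the cycloaddition (the only stereocentre left once ring C aromatises); C5 from hydrogenation anti to the C10 arm; C4 from enolate methylation anti to the same axial arm.

Key step: step 10

Numbering: abietane numbering is used for all tricycles; C20 is the CH2O carbon on C10 and defines the β face, C19 and C18 are the β and α carbons on C4.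
Assumption: the sense of induction of the BINOL–titanium Lewis acid with this diene is not established; BINOL is used as the enantiomer that proves to deliver the drawn configuration of 17.

**Step 1**
Reactants: 1 1,2,4-trimethoxybenzene
Product: 3 2-(2,3,6-trimethoxyphenyl)propan-2-ol, via (2,3,6-trimethoxyphenyl)lithium 2 (not isolated)
Conditions: n-BuLi, THF, 0 °C → rt; then acetone, −78 °C → rt
Reagents that add atoms: acetone, CC(C)=O; n-butyllithium (lithium of 2 only), [Li]CCCC
Why: Directed ortho-metalation removes the C3 proton flanked by two methoxy groups, and the aryllithium adds to the ketone carbonyl.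

**Step 2**
Reactants: 3 2-(2,3,6-trimethoxyphenyl)propan-2-ol
Product: 4 1,2,4-trimethoxy-3-(propan-2-yl)benzene
Conditions: Et3SiH, CF3CO2H, CH2Cl2, 0 °C → rt
Reagents that add atoms: none
Why: Ionic hydrogenation, in which acid ionises the tertiary benzylic alcohol to a cation stabilised by two ortho methoxy groups and the silane delivers hydride.

**Step 3**
Reactants: 4 1,2,4-trimethoxy-3-(propan-2-yl)benzene
Product: 5 2-methoxy-3-(propan-2-yl)cyclohexa-2,5-diene-1,4-dione (2-isopropyl-3-methoxy-1,4-benzoquinone)
Conditions: (NH4)2Ce(NO3)6, MeCN/H2O, 0 °C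
Reagents that add atoms: water, O
Why: Oxidative demethylation of the para-dimethoxy pair by tetravalent cerium gives the 1,4-quinone and keeps the third methoxy group, the usual outcome for 1,2,4-trimethoxyarenes.

**Step 4**
Reactants: 6 2-bromoprop-2-en-1-ol
Product: 7 [(2-bromoprop-2-en-1-yl)oxy](tert-butyl)dimethylsilane
Conditions: TBSCl, imidazole, CH2Cl2, rt
Reagents that add atoms: tert-butyl(chloro)dimethylsilane, CC(C)(C)[Si](C)(C)Cl
Why: Standard silylation of a primary allylic alcohol gives a non-coordinating ether that should survive Lewis acid, base and hydrogenation.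

**Step 5**
Reactants: 8 dimethyl 2-(prop-2-en-1-yl)propanedioate (dimethyl allylmalonate), 7 [(2-bromoprop-2-en-1-yl)oxy](tert-butyl)dimethylsilane
Product: 10 dimethyl 2-[4-({[tert-butyl(dimethyl)silyl]oxy}methyl)pent-4-en-1-yl]propanedioate, via B-alkyl-9-BBN adduct 9 (not isolated)
Conditions: 9-BBN, THF, 0 °C → rt; then 7, PdCl2(dppf) (5 mol %), K3PO4, DMF/H2O, 50 °C
Reagents that add atoms: 9-borabicyclo[3.3.1]nonane (boryl group of 9 only), B1C2CCCC1CCC2
Why: Anti-Markovnikov hydroboration of the terminal alkene followed by B-alkyl Suzuki–Miyaura coupling with the 1,1-disubstituted vinyl bromide under zerovalent palladium forms the C1–C10 bond and tolerates esters and the silyl ether.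

**Step 6**
Reactants: 10 dimethyl 2-[4-({[tert-butyl(dimethyl)silyl]oxy}methyl)pent-4-en-1-yl]propanedioate
Product: 11 dimethyl 2-[4-({[tert-butyl(dimethyl)silyl]oxy}methyl)pent-4-en-1-yl]-2-(prop-2-en-1-yl)propanedioate
Conditions: allyl bromide, Cs2CO3, MeCN, 50 °C
Reagents that add atoms: 3-bromoprop-1-ene (allyl bromide), C=CCBr
Why: SN2 C-alkylation of the monosubstituted malonate anion creates the quaternary C4 and brings in C5 and C6.

**Step 7**
Reactants: 11 dimethyl 2-[4-({[tert-butyl(dimethyl)silyl]oxy}methyl)pent-4-en-1-yl]-2-(prop-2-en-1-yl)propanedioate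
Product: 13 dimethyl 2-(5-{[tert-butyl(dimethyl)silyl]oxy}-4-oxopentyl)-2-(2-oxoethyl)propanedioate, via bis-ozonide 12 (not isolated)
Conditions: O3, CH2Cl2, −78 °C; then Me2S, −78 °C → rt
Reagents that add atoms: ozone, [O-][O+]=O
Why: Ozonolysis with reductive work-up cleaves both terminal alkenes in one operation, the allyl group to the C6 aldehyde and the 1,1-disubstituted alkene to the C10 ketone.

**Step 8**
Reactants: 13 dimethyl 2-(5-{[tert-butyl(dimethyl)silyl]oxy}-4-oxopentyl)-2-(2-oxoethyl)propanedioate
Product: 14 dimethyl 3-({[tert-butyl(dimethyl)silyl]oxy}methyl)-2-formylcyclohex-2-ene-1,1-dicarboxylate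
Conditions: piperidine, AcOH (0.3 equiv each), 4 Å MS, toluene, 70 °C
Reagents that add atoms: none
Why: Amine-catalysed intramolecular aldol condensation, in which the secondary amine condenses faster with the aldehyde so that its enamine carbon C5 attacks the C10 ketone (six-membered closure) and dehydration gives the C5=C10 enal of ring A, as in the classical cyclisation of keto-aldehydes to cycloalkene-1-carbaldehydes.

**Step 9**
Reactants: 14 dimethyl 3-({[tert-butyl(dimethyl)silyl]oxy}methyl)-2-formylcyclohex-2-ene-1,1-dicarboxylate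
Product: 15 dimethyl 3-({[tert-butyl(dimethyl)silyl]oxy}methyl)-2-ethenylcyclohex-2-ene-1,1-dicarboxylate
Conditions: Ph3PCH3Br, KOtBu, THF, 0 °C; then 14, 0 °C → rt
Reagents that add atoms: methyltriphenylphosphonium bromide (CH2 through its ylide), C[P+](c1ccccc1)(c1ccccc1)c1ccccc1.[Br-]
Why: Wittig methylenation of the hindered enal with the non-stabilised ylide leaves the esters untouched and installs the C6=C7 vinyl group, completing the achiral diene.

**Step 10**
Reactants: 15 dimethyl 3-({[tert-butyl(dimethyl)silyl]oxy}methyl)-2-ethenylcyclohex-2-ene-1,1-dicarboxylate, 5 2-isopropyl-3-methoxy-1,4-benzoquinone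
Product: 17 dimethyl (10R)-20-[(tert-butyldimethylsilyl)oxy]-11,14-dihydroxy-12-methoxyabieta-5,8,11,13-tetraene-18,19-dioate, via endo ene-dione cycloadduct 16 (not isolated)
Conditions: 15 (1.3 equiv), BINOL/TiCl2(OiPr)2 (1:1, 30 mol %, the BINOL enantiomer that gives (10R)-17), 4 Å MS, CH2Cl2, −30 → 0 °C; then Et3N, 0 °C → rt, argon
Reagents that add atoms: none
Why: Proposed new method: the BINOL–titanium dichloride Lewis acid should bind quinone 5 as a five-membered chelate through the C11 carbonyl and the C12 methoxy oxygen, which lowers the LUMO of the C8=C9 edge and makes C8 (β to the bound carbonyl) its electrophilic end, so that diene 15 adds in a concerted, asynchronous endo [4+2] in which the bond from the unsubstituted terminus C7 to C8 leads and the bond from the tetrasubstituted terminus C10 to C9 follows. The closest known reactions are the BINOL–titanium-catalysed enantioselective Diels–Alder additions of simple dienes to 2-methoxy-1,4-benzoquinones and the achiral Lewis-acid cycloadditions of quinones to 2-substituted 1-vinylcyclohexenes, whose combination on a diene with a fully substituted reacting terminus has not been shown. Ring B closes as a six-membered carbocycle by intermolecular suprafacial [4π+2π] addition across C7–C8 and C9–C10, and Et3N then enolises the cis-fused ene-dione 16 so that ring C becomes aromatic and C8 and C9 cease to be stereocentres. C10 is the one stereocentre that survives, and it is set by the face of the achiral diene that meets the quinone face left open by the BINOL ligand, which needs both facial discrimination by the ligand and a clean endo approach, since exo addition to the same quinone face would give the antipode. Regioselectivity (C7 to C8, C10 to C9) is secured by the chelate, which selects the C11 carbonyl over the vinylogous-ester C14 carbonyl, and by the larger HOMO coefficient at C7, while the tetrasubstituted, donor-bearing C12=C13 edge does not compete. The diene is used in slight excess so that no quinone remains to oxidise the product hydroquinone.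

**Step 11**
Reactants: 17 dimethyl (10R)-20-[(tert-butyldimethylsilyl)oxy]-11,14-dihydroxy-12-methoxyabieta-5,8,11,13-tetraene-18,19-dioate
Product: 18 dimethyl (10R)-20-[(tert-butyldimethylsilyl)oxy]-11,12,14-trimethoxyabieta-5,8,11,13-tetraene-18,19-dioate
Conditions: MeI, Cs2CO3, DMF, 40 °C, argon
Reagents that add atoms: iodomethane, CI
Why: Williamson O-methylation protects the air-sensitive hydroquinone and leaves the C11/C14 pair as the para-dimethoxy unit that is unmasked oxidatively at the end.

**Step 12**
Reactants: 18 dimethyl (10R)-20-[(tert-butyldimethylsilyl)oxy]-11,12,14-trimethoxyabieta-5,8,11,13-tetraene-18,19-dioate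
Product: 19 dimethyl 20-[(tert-butyldimethylsilyl)oxy]-11,12,14-trimethoxy-5α-abieta-8,11,13-triene-18,19-dioate
Conditions: H2 (5 bar), 10% Pd/C, EtOAc, rt
Reagents that add atoms: none
Why: Heterogeneous hydrogenation should deliver hydrogen to the C5=C6 alkene from the α face, opposite the C10 CH2OSi arm, as in the reduction of 5-ene steroids and 4,4-disubstituted hexahydrophenanthrenes to trans-fused products, which sets C5 (H α).

**Step 13**
Reactants: 19 dimethyl 20-[(tert-butyldimethylsilyl)oxy]-11,12,14-trimethoxy-5α-abieta-8,11,13-triene-18,19-dioate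
Product: 20 methyl 20-[(tert-butyldimethylsilyl)oxy]-11,12,14-trimethoxy-18-nor-5α-abieta-8,11,13-trien-19-oate (both C4 epimers)
Conditions: LiCl, H2O, DMSO, 150 °C
Reagents that add atoms: none
Why: Krapcho dealkoxycarbonylation (chloride demethylates one ester by SN2 and the carboxylate loses CO2); the C4 configuration of 20 does not matter because C4 is planarised in the next step.

**Step 14**
Reactants: 20 methyl 20-[(tert-butyldimethylsilyl)oxy]-11,12,14-trimethoxy-18-nor-5α-abieta-8,11,13-trien-19-oate
Product: 22 methyl 20-[(tert-butyldimethylsilyl)oxy]-11,12,14-trimethoxy-5α-abieta-8,11,13-trien-19-oate (4α-CH3, 4β-CO2CH3), via lithium ester enolate 21 (not isolated)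
Conditions: LiN(iPr)2, THF, −78 → −40 °C; then MeI, −78 °C → rt
Reagents that add atoms: iodomethane, CI; lithium diisopropylamide (lithium of 21 only), CC(C)N([Li])C(C)C
Why: Ester enolate alkylation in which iodomethane approaches the exocyclic C4 enolate equatorially from the α face, anti to the axial C10 arm (1,3-diaxial control, as in methylations of podocarpate-type C4 ester enolates), so the methyl ends α and the ester β.

**Step 15**
Reactants: 22 methyl 20-[(tert-butyldimethylsilyl)oxy]-11,12,14-trimethoxy-5α-abieta-8,11,13-trien-19-oate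
Product: 24 11,12,14-trimethoxy-5α-abieta-8,11,13-trien-19,20-olide, via C20 hydroxy ester 23 (not isolated)
Conditions: Bu4NF, THF, 0 → 50 °C
Reagents that add atoms: none
Why: Fluoride desilylation frees the C20 oxygen, which sits 1,3-diaxial to the β ester and closes the six-membered lactone by acyl substitution with loss of methanol.

**Step 16**
Reactants: 24 11,12,14-trimethoxy-5α-abieta-8,11,13-trien-19,20-olide
Product: 25 11,12,14-trimethoxy-7-oxo-5α-abieta-8,11,13-trien-19,20-olide
Conditions: CrO3, AcOH/H2O, rt
Reagents that add atoms: chromium trioxide, O=[Cr](=O)=O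
Why: Benzylic oxidation by hexavalent chromium at C7, the only unhindered benzylic methylene (para to the C12 methoxy group), as in the known conversion of abietatrienes into their 7-ketones; the isopropyl methine is held in the ring plane by two ortho methoxy groups.

**Step 17**
Reactants: 25 11,12,14-trimethoxy-7-oxo-5α-abieta-8,11,13-trien-19,20-olide
Product: 27 (4S,5R,10R)-11,14-dihydroxy-12-methoxy-7-oxoabieta-8,11,13-trien-19,20-olide (CNP0159814.2), via 7-oxo quinone 26 (not isolated)
Conditions: (NH4)2Ce(NO3)6, MeCN/H2O, 0 °C; then aq. Na2S2O4, EtOAc, rt, argon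
Reagents that add atoms: water, O
Why: Tetravalent cerium oxidatively demethylates only the para-related C11/C14 methoxy groups to the quinone while the C12 methoxy survives, and dithionite reduces the quinone to the hydroquinone, whose C14 hydroxyl is hydrogen-bonded to the C7 ketone.

**Compound list**
1 | 1,2,4-trimethoxybenzene | COc1ccc(OC)c(OC)c1 | starting material
2 | (2,3,6-trimethoxyphenyl)lithium | COc1ccc(OC)c([Li])c1OC | intermediate (not isolated)
3 | 2-(2,3,6-trimethoxyphenyl)propan-2-ol | COc1ccc(OC)c(C(C)(C)O)c1OC | intermediate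
4 | 1,2,4-trimethoxy-3-(propan-2-yl)benzene | COc1ccc(OC)c(C(C)C)c1OC | intermediate
5 | 2-isopropyl-3-methoxy-1,4-benzoquinone | COC1=C(C(C)C)C(=O)C=CC1=O | intermediate
6 | 2-bromoprop-2-en-1-ol | OCC(Br)=C | starting material
7 | [(2-bromoprop-2-en-1-yl)oxy](tert-butyl)dimethylsilane | C=C(Br)CO[Si](C)(C)C(C)(C)C | intermediate
8 | dimethyl 2-(prop-2-en-1-yl)propanedioate | C=CCC(C(=O)OC)C(=O)OC | starting material
9 | dimethyl 2-[3-(9-borabicyclo[3.3.1]nonan-9-yl)propyl]propanedioate | COC(=O)C(CCCB1C2CCCC1CCC2)C(=O)OC | intermediate (not isolated)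
10 | dimethyl 2-[4-({[tert-butyl(dimethyl)silyl]oxy}methyl)pent-4-en-1-yl]propanedioate | COC(=O)C(CCCC(=C)CO[Si](C)(C)C(C)(C)C)C(=O)OC | intermediate
11 | dimethyl 2-[4-({[tert-butyl(dimethyl)silyl]oxy}methyl)pent-4-en-1-yl]-2-(prop-2-en-1-yl)propanedioate | C=CCC(CCCC(=C)CO[Si](C)(C)C(C)(C)C)(C(=O)OC)C(=O)OC | intermediate
12 | bis-ozonide of 11 (two 1,2,4-trioxolanes, stereocentres undefined) | COC(=O)C(CC1OCOO1)(CCCC1(CO[Si](C)(C)C(C)(C)C)OCOO1)C(=O)OC | intermediate (not isolated)
13 | dimethyl 2-(5-{[tert-butyl(dimethyl)silyl]oxy}-4-oxopentyl)-2-(2-oxoethyl)propanedioate | O=CCC(CCCC(=O)CO[Si](C)(C)C(C)(C)C)(C(=O)OC)C(=O)OC | intermediate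
14 | dimethyl 3-({[tert-butyl(dimethyl)silyl]oxy}methyl)-2-formylcyclohex-2-ene-1,1-dicarboxylate | O=CC1=C(CO[Si](C)(C)C(C)(C)C)CCCC1(C(=O)OC)C(=O)OC | intermediate
15 | dimethyl 3-({[tert-butyl(dimethyl)silyl]oxy}methyl)-2-ethenylcyclohex-2-ene-1,1-dicarboxylate | C=CC1=C(CO[Si](C)(C)C(C)(C)C)CCCC1(C(=O)OC)C(=O)OC | intermediate
16 | dimethyl 20-[(tert-butyldimethylsilyl)oxy]-12-methoxy-11,14-dioxoabieta-5,12-diene-18,19-dioate, endo adduct (8β-H, 9β-H, 10β-CH2OSi) | COC1=C(C(C)C)C(=O)[C@@H]2CC=C3C(C(=O)OC)(C(=O)OC)CCC[C@]3(CO[Si](C)(C)C(C)(C)C)[C@@H]2C1=O | intermediate (not isolated)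
17 | dimethyl (10R)-20-[(tert-butyldimethylsilyl)oxy]-11,14-dihydroxy-12-methoxyabieta-5,8,11,13-tetraene-18,19-dioate | COc1c(O)c2c(c(O)c1C(C)C)CC=C1[C@]2(CO[Si](C)(C)C(C)(C)C)CCCC1(C(=O)OC)C(=O)OC | intermediate
18 | dimethyl (10R)-20-[(tert-butyldimethylsilyl)oxy]-11,12,14-trimethoxyabieta-5,8,11,13-tetraene-18,19-dioate | COc1c(OC)c2c(c(OC)c1C(C)C)CC=C1[C@]2(CO[Si](C)(C)C(C)(C)C)CCCC1(C(=O)OC)C(=O)OC | intermediate
19 | dimethyl 20-[(tert-butyldimethylsilyl)oxy]-11,12,14-trimethoxy-5α-abieta-8,11,13-triene-18,19-dioate (5α-H, 10β-CH2OSi) | COc1c(OC)c2c(c(OC)c1C(C)C)CC[C@@H]1[C@]2(CO[Si](C)(C)C(C)(C)C)CCCC1(C(=O)OC)C(=O)OC | intermediate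
20 | methyl 20-[(tert-butyldimethylsilyl)oxy]-11,12,14-trimethoxy-18-nor-5α-abieta-8,11,13-trien-19-oate (both C4 epimers) | COc1c(OC)c2c(c(OC)c1C(C)C)CC[C@@H]1[C@]2(CO[Si](C)(C)C(C)(C)C)CCCC1C(=O)OC | intermediate
21 | lithium enolate of 20 (C4=C19 ketene acetal) | COc1c(OC)c2c(c(OC)c1C(C)C)CC[C@@H]1[C@]2(CO[Si](C)(C)C(C)(C)C)CCCC1=C(O[Li])OC | intermediate (not isolated)
22 | methyl 20-[(tert-butyldimethylsilyl)oxy]-11,12,14-trimethoxy-5α-abieta-8,11,13-trien-19-oate (4α-CH3, 4β-CO2CH3) | COc1c(OC)c2c(c(OC)c1C(C)C)CC[C@@H]1[C@]2(CO[Si](C)(C)C(C)(C)C)CCC[C@]1(C)C(=O)OC | intermediate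
23 | methyl 20-hydroxy-11,12,14-trimethoxy-5α-abieta-8,11,13-trien-19-oate | COc1c(OC)c2c(c(OC)c1C(C)C)CC[C@@H]1[C@]2(CO)CCC[C@]1(C)C(=O)OC | intermediate (not isolated)
24 | 11,12,14-trimethoxy-5α-abieta-8,11,13-trien-19,20-olide | COc1c(OC)c2c(c(OC)c1C(C)C)CC[C@@H]1[C@]23CCC[C@]1(C)C(=O)OC3 | intermediate
25 | 11,12,14-trimethoxy-7-oxo-5α-abieta-8,11,13-trien-19,20-olide | COc1c(OC)c2c(c(OC)c1C(C)C)C(=O)C[C@@H]1[C@]23CCC[C@]1(C)C(=O)OC3 | intermediate
26 | 12-methoxy-7,11,14-trioxo-5α-abieta-8,12-dien-19,20-olide | COC1C(=O)C2=C(C(=O)C=1C(C)C)C(=O)C[C@@H]1[C@]23CCC[C@]1(C)C(=O)OC3 | intermediate (not isolated)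
27 | (4S,5R,10R)-11,14-dihydroxy-12-methoxy-7-oxoabieta-8,11,13-trien-19,20-olide | COc1c(O)c2c(c(O)c1C(C)C)C(=O)C[C@@H]1[C@]23CCC[C@]1(C)C(=O)OC3 | target

**Step count**
Total: 17 steps. Longest linear sequence: 14 steps (6 → 27, steps 4–17).

**Steps most likely to fail**

Step 10. The diene carries the CH2OSi group in the inside (Z) position of its reacting terminus, so the cycloaddition has to pass through a strained s-cis conformer and may be slow. Weak facial discrimination by the ligand, or leakage through an exo approach, would erode the enantiomeric purity at C10. The fallback uses known chemistry and sets out from 15 and 5. SnCl4 (1 equiv, CH2Cl2, −78 → −20 °C) is a stronger achiral Lewis acid that chelates the same carbonyl/methoxy pair and so keeps the regiochemistry. After Et3N it should give racemic hydroquinone F1. Methylation as in step 11 gives racemic trimethyl ether F2, which is resolved by preparative chromatography on a cellulose-carbamate chiral stationary phase. The (10R) enantiomer is 18, where the route is rejoined.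

Step 8. The ketone may enolise and attack the aldehyde instead, closing to a 1-acylcyclohexene. The neopentyl enamine carbon C5 may add too slowly to the ketone. The allylic silyloxy group of the product may be lost by vinylogous elimination. The fallback sets out from 10 and replaces carbonyl condensation by metathesis. Electrophilic ethynylation of the malonate anion (KOtBu, 1-[(trimethylsilyl)ethynyl]-1,2-benziodoxol-3(1H)-one, Bu4NF, THF, −78 °C) gives ethynyl malonate F3. Ring-closing enyne metathesis in the exo mode (second-generation Grubbs catalyst RuCl2(H2IMes)(PCy3)(=CHPh), ethylene atmosphere, toluene, 80 °C) forms the C5=C10 ring alkene and the C6=C7 vinyl group together and comes back to the route at 15.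

Step 16. The oxidant may attack the electron-rich trimethoxyarene (premature oxidative demethylation) or the isopropyl methine instead of C7, or conversion at the peri-hindered C7 may stop short. The fallback sets out from 24 and functionalises C7 in stages. Radical benzylic bromination (NBS, AIBN, PhCF3, 80 °C; every ring position is substituted) gives 7-bromide F4. Its p-alkoxybenzylic C–Br bond is solvolysed (Ag2CO3, acetone/H2O, rt) to 7-alcohol F5. Dess–Martin oxidation then returns to the route at 25.

**Further compounds**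
F1 | step 10 | racemic hydroquinone (racemate of 17) | COc1c(O)c2c(c(O)c1C(C)C)CC=C1C2(CO[Si](C)(C)C(C)(C)C)CCCC1(C(=O)OC)C(=O)OC
F2 | step 10 | racemic trimethyl ether (racemate of 18) | COc1c(OC)c2c(c(OC)c1C(C)C)CC=C1C2(CO[Si](C)(C)C(C)(C)C)CCCC1(C(=O)OC)C(=O)OC
F3 | step 8 | ethynyl malonate: dimethyl 2-[4-({[tert-butyl(dimethyl)silyl]oxy}methyl)pent-4-en-1-yl]-2-ethynylpropanedioate | C#CC(CCCC(=C)CO[Si](C)(C)C(C)(C)C)(C(=O)OC)C(=O)OC
F4 | step 16 | 7-bromide: 7-bromo-11,12,14-trimethoxy-5α-abieta-8,11,13-trien-19,20-olide (C7 epimers) | COc1c(OC)c2c(c(OC)c1C(C)C)C(Br)C[C@@H]1[C@]23CCC[C@]1(C)C(=O)OC3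
F5 | step 16 | 7-alcohol: 7-hydroxy-11,12,14-trimethoxy-5α-abieta-8,11,13-trien-19,20-olide (C7 epimers) | COc1c(OC)c2c(c(OC)c1C(C)C)C(O)C[C@@H]1[C@]23CCC[C@]1(C)C(=O)OC3
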